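**Assumption:** the SMILES fixes the absolute configuration. Ring atoms are numbered as in the 12‑oxabicyclo[9.1.0]dodecane name of the target: C1/C11 oxirane carbons, C2 ester carbinol, C3=C4 and C7=C8 alkenes, C5 quaternary carbon.

## Retrosynthetic overview

1. Target 36 ⇐ senecioylation of C2–OH and iBu2AlH reduction of the macrocyclic ethyl enoate 31 (gives C8–CH2OH), with silyl ether changes in between.
2. The 11‑membered carbocycle (second ring formed, step 26) ⇐ intramolecular Horner–Wadsworth–Emmons closure of C7=C8 from phosphono ester aldehyde 30.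
3. Key disconnection C3–C4 ⇐ intermolecular aldol of the lithium enolate of epoxy methyl ketone 19 with α‑quaternary aldehyde 10; dehydration gives the E‑enone and chelation‑controlled reduction sets C2.
4. Ketone 19 ⇐ Sharpless epoxidation (oxirane, first ring formed, step 13; sets C1/C11) of a (Z)‑allylic alcohol made by Still–Gennari olefination of 3‑silyloxypropanal.
5. Aldehyde 10 ⇐ geraniol by Sharpless epoxidation and stereospecific epoxy silyl ether rearrangement (sets C5), then methylenation and hydroboration.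

## Route

### Western aldehyde 10 (steps 1–8)

**Step 1**
Reactants: 1 geraniol
Product: 2 [(2R,3R)-3-methyl-3-(4-methylpent-3-en-1-yl)oxiran-2-yl]methanol
Conditions: Ti(OiPr)4 (5 mol%), D‑(−)‑diethyl tartrate (7.5 mol%), tBuOOH, 4 Å MS, CH2Cl2, −20 °C
Reagents that add atoms: tert‑butyl hydroperoxide, CC(C)(C)OO
Why: Sharpless asymmetric epoxidation of the allylic alcohol only; the D‑tartrate delivers oxygen to the face that gives the (2R,3R)‑epoxide (about 95% ee expected), and the remote trisubstituted alkene is untouched.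

**Step 2**
Reactants: 2 [(2R,3R)-3-methyl-3-(4-methylpent-3-en-1-yl)oxiran-2-yl]methanol
Product: 3 tert-butyldimethyl{[(2R,3R)-3-methyl-3-(4-methylpent-3-en-1-yl)oxiran-2-yl]methoxy}silane
Conditions: TBSCl, imidazole, DMF, 0 °C to rt
Reagents that add atoms: tert‑butyldimethylsilyl chloride, CC(C)(C)[Si](C)(C)Cl
Why: Standard silylation of a primary alcohol; no stereocentre is touched.

**Step 3**
Reactants: 3 tert-butyldimethyl{[(2R,3R)-3-methyl-3-(4-methylpent-3-en-1-yl)oxiran-2-yl]methoxy}silane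
Product: 4 (2R)-2-{[(tert-butyldimethylsilyl)oxy]methyl}-2,6-dimethylhept-5-enal
Conditions: MeAl(OAr)2 (2 equiv; Ar = 4‑bromo‑2,6‑di‑tert‑butylphenyl; from Me3Al + 2 ArOH), CH2Cl2, −78 °C
Reagents that add atoms: none
Why: Lewis‑acid‑promoted semipinacol rearrangement of an epoxy silyl ether: the tertiary C–O bond ionises and the siloxymethyl group shifts anti to it (inversion), so the epoxide chirality becomes the all‑carbon quaternary centre.

**Step 4**
Reactants: 4 (2R)-2-{[(tert-butyldimethylsilyl)oxy]methyl}-2,6-dimethylhept-5-enal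
Product: 5 tert-butyl{[(2S)-2-ethenyl-2,6-dimethylhept-5-en-1-yl]oxy}dimethylsilane
Conditions: Ph3PCH3Br, KOtBu, THF, 0 °C to rt
Reagents that add atoms: methyltriphenylphosphonium bromide, C[P+](c1ccccc1)(c1ccccc1)c1ccccc1.[Br-]
Why: Wittig methylenation of a non‑enolisable α‑quaternary aldehyde; the stereocentre cannot epimerise (the descriptor changes only by CIP priority).

**Step 5**
Reactants: 5 tert-butyl{[(2S)-2-ethenyl-2,6-dimethylhept-5-en-1-yl]oxy}dimethylsilane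
Product: 7 (3S)-3-{[(tert-butyldimethylsilyl)oxy]methyl}-3,7-dimethyloct-6-en-1-ol, via B-alkyl-9-BBN adduct 6 (not isolated)
Conditions: 9‑BBN, THF, 0 °C to rt; then NaOH, H2O2, 0 °C
Reagents that add atoms: 9‑borabicyclo[3.3.1]nonane, B1C2CCCC1CCC2 (boron of intermediate 6 only); hydrogen peroxide, OO
Why: Anti‑Markovnikov hydroboration–oxidation; 9‑BBN reacts with the monosubstituted vinyl group far faster than with the trisubstituted alkene.

**Step 6**
Reactants: 7 (3S)-3-{[(tert-butyldimethylsilyl)oxy]methyl}-3,7-dimethyloct-6-en-1-ol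
Product: 8 tert-butyl{[(2S)-2-{2-[(4-methoxyphenyl)methoxy]ethyl}-2,6-dimethylhept-5-en-1-yl]oxy}dimethylsilane
Conditions: NaH, 4‑methoxybenzyl chloride, nBu4NI (cat.), THF/DMF, 0 °C to rt
Reagents that add atoms: 4‑methoxybenzyl chloride, COc1ccc(CCl)cc1
Why: Williamson etherification; the PMB ether later survives fluoride, base, hydride and silylation and is removed oxidatively.

**Step 7**
Reactants: 8 tert-butyl{[(2S)-2-{2-[(4-methoxyphenyl)methoxy]ethyl}-2,6-dimethylhept-5-en-1-yl]oxy}dimethylsilane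
Product: 9 (2S)-2-{2-[(4-methoxyphenyl)methoxy]ethyl}-2,6-dimethylhept-5-en-1-ol
Conditions: nBu4NF, THF, rt
Reagents that add atoms: none
Why: Fluoride desilylation; the PMB ether and alkene are inert.

**Step 8**
Reactants: 9 (2S)-2-{2-[(4-methoxyphenyl)methoxy]ethyl}-2,6-dimethylhept-5-en-1-ol
Product: 10 (2S)-2-{2-[(4-methoxyphenyl)methoxy]ethyl}-2,6-dimethylhept-5-enal
Conditions: (nPr4N)RuO4 (5 mol%), N‑methylmorpholine N‑oxide, 4 Å MS, CH2Cl2, rt
Reagents that add atoms: none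
Why: Ley–Griffith oxidation under neutral conditions gives the non‑enolisable aldehyde without acid that could trigger a carbonyl‑ene reaction with the prenyl alkene.

### Eastern ketone 19 (steps 9–16)

**Step 9**
Reactants: 11 propane-1,3-diol
Product: 12 3-[(tert-butyldimethylsilyl)oxy]propan-1-ol
Conditions: NaH (1.0 equiv), THF; then TBSCl (1.0 equiv), rt
Reagents that add atoms: tert‑butyldimethylsilyl chloride, CC(C)(C)[Si](C)(C)Cl
Why: Monosilylation through the sparingly soluble monosodium alkoxide gives the mono‑ether selectively.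

**Step 10**
Reactants: 12 3-[(tert-butyldimethylsilyl)oxy]propan-1-ol
Product: 13 3-[(tert-butyldimethylsilyl)oxy]propanal
Conditions: (nPr4N)RuO4 (5 mol%), N‑methylmorpholine N‑oxide, 4 Å MS, CH2Cl2, rt
Reagents that add atoms: none
Why: Ley–Griffith oxidation; neutral conditions avoid β‑elimination of the silyloxy group.

**Step 11**
Reactants: 13 3-[(tert-butyldimethylsilyl)oxy]propanal
Product: 14 ethyl (2Z)-5-[(tert-butyldimethylsilyl)oxy]-2-methylpent-2-enoate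
Conditions: (CF3CH2O)2P(O)CH(CH3)CO2Et, KN(SiMe3)2, 18‑crown‑6, THF, −78 °C
Reagents that add atoms: ethyl 2‑[bis(2,2,2‑trifluoroethoxy)phosphoryl]propanoate, CCOC(=O)C(C)P(=O)(OCC(F)(F)F)OCC(F)(F)F
Why: Still–Gennari variant of the Horner–Wadsworth–Emmons reaction; fast, irreversible elimination from the kinetic adduct gives the (Z)‑trisubstituted enoate (ester cis to the chain).

**Step 12**
Reactants: 14 ethyl (2Z)-5-[(tert-butyldimethylsilyl)oxy]-2-methylpent-2-enoate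
Product: 15 (2Z)-5-[(tert-butyldimethylsilyl)oxy]-2-methylpent-2-en-1-ol
Conditions: iBu2AlH (2.2 equiv), CH2Cl2, −78 °C
Reagents that add atoms: none
Why: 1,2‑Reduction of the enoate to the allylic alcohol with retention of the Z geometry.

**Step 13**
Reactants: 15 (2Z)-5-[(tert-butyldimethylsilyl)oxy]-2-methylpent-2-en-1-ol
Product: 16 [(2S,3R)-3-{2-[(tert-butyldimethylsilyl)oxy]ethyl}-2-methyloxiran-2-yl]methanol
Conditions: Ti(OiPr)4 (10 mol%), L‑(+)‑diethyl tartrate (12 mol%), tBuOOH, 4 Å MS, CH2Cl2, −20 °C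
Reagents that add atoms: tert‑butyl hydroperoxide, CC(C)(C)OO
Why: Sharpless asymmetric epoxidation; the L‑tartrate sets both oxirane centres (C1 and C11 of the target) as the cis‑(2S,3R) epoxide (about 90% ee expected for a Z‑trisubstituted substrate; the minor enantiomer becomes a separable diastereomer after step 17).

**Step 14**
Reactants: 16 [(2S,3R)-3-{2-[(tert-butyldimethylsilyl)oxy]ethyl}-2-methyloxiran-2-yl]methanol
Product: 17 (2R,3R)-3-{2-[(tert-butyldimethylsilyl)oxy]ethyl}-2-methyloxirane-2-carbaldehyde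
Conditions: (nPr4N)RuO4 (5 mol%), N‑methylmorpholine N‑oxide, 4 Å MS, CH2Cl2, 0 °C to rt
Reagents that add atoms: none
Why: Ley–Griffith oxidation; the α‑carbon is fully substituted, so the epoxy aldehyde cannot epimerise (the descriptor changes only by CIP priority).

**Step 15**
Reactants: 17 (2R,3R)-3-{2-[(tert-butyldimethylsilyl)oxy]ethyl}-2-methyloxirane-2-carbaldehyde
Product: 18 1-[(2S,3R)-3-{2-[(tert-butyldimethylsilyl)oxy]ethyl}-2-methyloxiran-2-yl]ethan-1-ol (both carbinol epimers)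
Conditions: MeMgBr, THF, −78 °C
Reagents that add atoms: methylmagnesium bromide, C[Mg]Br
Why: Grignard addition to the aldehyde is much faster than epoxide opening at −78 °C; the new carbinol centre is erased in step 16.

**Step 16**
Reactants: 18 1-[(2S,3R)-3-{2-[(tert-butyldimethylsilyl)oxy]ethyl}-2-methyloxiran-2-yl]ethan-1-ol
Product: 19 1-[(2R,3R)-3-{2-[(tert-butyldimethylsilyl)oxy]ethyl}-2-methyloxiran-2-yl]ethan-1-one
Conditions: (nPr4N)RuO4 (5 mol%), N‑methylmorpholine N‑oxide, 4 Å MS, CH2Cl2, rt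
Reagents that add atoms: none
Why: Ley–Griffith oxidation converges both epimers to one epoxy methyl ketone.

### Union, ring closure and endgame (steps 17–31)

**Step 17 (key step)**
Reactants: 19 1-[(2R,3R)-3-{2-[(tert-butyldimethylsilyl)oxy]ethyl}-2-methyloxiran-2-yl]ethan-1-one; 10 (2S)-2-{2-[(4-methoxyphenyl)methoxy]ethyl}-2,6-dimethylhept-5-enal
Product: 21 (4S)-1-[(2R,3R)-3-{2-[(tert-butyldimethylsilyl)oxy]ethyl}-2-methyloxiran-2-yl]-3-hydroxy-4-{2-[(4-methoxyphenyl)methoxy]ethyl}-4,8-dimethylnon-7-en-1-one (both C3 epimers), via lithium enolate 20 (not isolated)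
Conditions: LiN(iPr)2 (1.05 equiv), THF, −78 °C; then 10, −78 °C; AcOH quench at −78 °C
Reagents that add atoms: lithium diisopropylamide, CC(C)N([Li])C(C)C (lithium of intermediate 20 only)
Why: Directed intermolecular aldol addition: the ketone can enolise only at its methyl group and the aldehyde has no α‑hydrogen, so one cross‑aldol constitution forms; the new carbinol centre is uncontrolled and is removed in step 18.

**Step 18**
Reactants: 21 (4S)-1-[(2R,3R)-3-{2-[(tert-butyldimethylsilyl)oxy]ethyl}-2-methyloxiran-2-yl]-3-hydroxy-4-{2-[(4-methoxyphenyl)methoxy]ethyl}-4,8-dimethylnon-7-en-1-one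
Product: 23 (2E,4S)-1-[(2R,3R)-3-{2-[(tert-butyldimethylsilyl)oxy]ethyl}-2-methyloxiran-2-yl]-4-{2-[(4-methoxyphenyl)methoxy]ethyl}-4,8-dimethylnona-2,7-dien-1-one, via mesylate 22 (not isolated)
Conditions: MsCl, Et3N, CH2Cl2, 0 °C; then DBU, rt
Reagents that add atoms: methanesulfonyl chloride, CS(=O)(=O)Cl (mesyl group of intermediate 22 only)
Why: Mesylation and E1cB elimination complete the aldol condensation; the bulky quaternary substituent enforces the E‑enone, and the γ‑carbon is quaternary so no deconjugation is possible.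

**Step 19**
Reactants: 23 (2E,4S)-1-[(2R,3R)-3-{2-[(tert-butyldimethylsilyl)oxy]ethyl}-2-methyloxiran-2-yl]-4-{2-[(4-methoxyphenyl)methoxy]ethyl}-4,8-dimethylnona-2,7-dien-1-one
Product: 24 (1S,2E,4S)-1-[(2S,3R)-3-{2-[(tert-butyldimethylsilyl)oxy]ethyl}-2-methyloxiran-2-yl]-4-{2-[(4-methoxyphenyl)methoxy]ethyl}-4,8-dimethylnona-2,7-dien-1-ol
Conditions: Zn(BH4)2, Et2O, −20 °C to 0 °C
Reagents that add atoms: none
Why: Chelation‑controlled 1,2‑reduction of an α,β‑epoxy ketone: zinc bridges the carbonyl and oxirane oxygens and hydride adds anti to the oxirane C–C bond, giving the erythro (1S) epoxy alcohol, which is C2 of the target.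

**Step 20**
Reactants: 24 (1S,2E,4S)-1-[(2S,3R)-3-{2-[(tert-butyldimethylsilyl)oxy]ethyl}-2-methyloxiran-2-yl]-4-{2-[(4-methoxyphenyl)methoxy]ethyl}-4,8-dimethylnona-2,7-dien-1-ol
Product: 25 tert-butyl({(1S,2E,4S)-1-[(2R,3R)-3-{2-[(tert-butyldimethylsilyl)oxy]ethyl}-2-methyloxiran-2-yl]-4-{2-[(4-methoxyphenyl)methoxy]ethyl}-4,8-dimethylnona-2,7-dien-1-yl}oxy)dimethylsilane
Conditions: TBSOTf, 2,6‑lutidine, CH2Cl2, −78 °C to 0 °C
Reagents that add atoms: tert‑butyldimethylsilyl trifluoromethanesulfonate, CC(C)(C)[Si](C)(C)OS(=O)(=O)C(F)(F)F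
Why: Silylation of the hindered secondary epoxy alcohol blocks Payne rearrangement and oxidation in the following steps.

**Step 21**
Reactants: 25 tert-butyl({(1S,2E,4S)-1-[(2R,3R)-3-{2-[(tert-butyldimethylsilyl)oxy]ethyl}-2-methyloxiran-2-yl]-4-{2-[(4-methoxyphenyl)methoxy]ethyl}-4,8-dimethylnona-2,7-dien-1-yl}oxy)dimethylsilane
Product: 26 2-[(2R,3R)-3-[(1S,2E,4S)-1-[(tert-butyldimethylsilyl)oxy]-4-{2-[(4-methoxyphenyl)methoxy]ethyl}-4,8-dimethylnona-2,7-dien-1-yl]-3-methyloxiran-2-yl]ethan-1-ol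
Conditions: HF·pyridine, pyridine, THF, 0 °C
Reagents that add atoms: none
Why: Selective desilylation: the unhindered primary silyl ether cleaves much faster than the secondary one flanked by the tetrasubstituted oxirane carbon.

**Step 22**
Reactants: 26 2-[(2R,3R)-3-[(1S,2E,4S)-1-[(tert-butyldimethylsilyl)oxy]-4-{2-[(4-methoxyphenyl)methoxy]ethyl}-4,8-dimethylnona-2,7-dien-1-yl]-3-methyloxiran-2-yl]ethan-1-ol
Product: 27 tert-butyl({(1S,2E,4S)-1-[(2R,3R)-3-(2-iodoethyl)-2-methyloxiran-2-yl]-4-{2-[(4-methoxyphenyl)methoxy]ethyl}-4,8-dimethylnona-2,7-dien-1-yl}oxy)dimethylsilane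
Conditions: I2, PPh3, imidazole, CH2Cl2, 0 °C
Reagents that add atoms: iodine, II
Why: Appel iodination of the primary alcohol under imidazole‑buffered conditions that spare the epoxide.

**Step 23**
Reactants: 27 tert-butyl({(1S,2E,4S)-1-[(2R,3R)-3-(2-iodoethyl)-2-methyloxiran-2-yl]-4-{2-[(4-methoxyphenyl)methoxy]ethyl}-4,8-dimethylnona-2,7-dien-1-yl}oxy)dimethylsilane
Product: 28 ethyl 4-[(2R,3R)-3-[(1S,2E,4S)-1-[(tert-butyldimethylsilyl)oxy]-4-{2-[(4-methoxyphenyl)methoxy]ethyl}-4,8-dimethylnona-2,7-dien-1-yl]-3-methyloxiran-2-yl]-2-(diethoxyphosphoryl)butanoate (both C2 epimers)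
Conditions: (EtO)2P(O)CH2CO2Et (3 equiv), NaH, DMF, 0 °C; then 27, 55 °C
Reagents that add atoms: triethyl phosphonoacetate, CCOC(=O)CP(=O)(OCC)OCC
Why: SN2 alkylation of the soft phosphonoacetate carbanion by the primary iodide; excess nucleophile suppresses dialkylation, and the new centre is lost in step 26.

**Step 24**
Reactants: 28 ethyl 4-[(2R,3R)-3-[(1S,2E,4S)-1-[(tert-butyldimethylsilyl)oxy]-4-{2-[(4-methoxyphenyl)methoxy]ethyl}-4,8-dimethylnona-2,7-dien-1-yl]-3-methyloxiran-2-yl]-2-(diethoxyphosphoryl)butanoate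
Product: 29 ethyl 4-[(2R,3R)-3-[(1S,2E,4S)-1-[(tert-butyldimethylsilyl)oxy]-4-(2-hydroxyethyl)-4,8-dimethylnona-2,7-dien-1-yl]-3-methyloxiran-2-yl]-2-(diethoxyphosphoryl)butanoate
Conditions: DDQ, CH2Cl2/pH 7 buffer, 0 °C to rt
Reagents that add atoms: none
Why: Oxidative cleavage of the PMB ether; buffered conditions spare the epoxide, silyl ether and alkenes.

**Step 25**
Reactants: 29 ethyl 4-[(2R,3R)-3-[(1S,2E,4S)-1-[(tert-butyldimethylsilyl)oxy]-4-(2-hydroxyethyl)-4,8-dimethylnona-2,7-dien-1-yl]-3-methyloxiran-2-yl]-2-(diethoxyphosphoryl)butanoate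
Product: 30 ethyl 4-[(2R,3R)-3-[(1S,2E,4S)-1-[(tert-butyldimethylsilyl)oxy]-4,8-dimethyl-4-(2-oxoethyl)nona-2,7-dien-1-yl]-3-methyloxiran-2-yl]-2-(diethoxyphosphoryl)butanoate
Conditions: (nPr4N)RuO4 (5 mol%), N‑methylmorpholine N‑oxide, 4 Å MS, CH2Cl2, rt; used at once
Reagents that add atoms: none
Why: Ley–Griffith oxidation gives the aldehyde under neutral conditions, avoiding a carbonyl‑ene reaction with the prenyl alkene.

**Step 26**
Reactants: 30 ethyl 4-[(2R,3R)-3-[(1S,2E,4S)-1-[(tert-butyldimethylsilyl)oxy]-4,8-dimethyl-4-(2-oxoethyl)nona-2,7-dien-1-yl]-3-methyloxiran-2-yl]-2-(diethoxyphosphoryl)butanoate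
Product: 31 ethyl (1R,2S,3E,5S,7E,11R)-2-[(tert-butyldimethylsilyl)oxy]-1,5-dimethyl-5-(4-methylpent-3-en-1-yl)-12-oxabicyclo[9.1.0]dodeca-3,7-diene-8-carboxylate (ring numbered as in the target)
Conditions: LiCl, DBU, MeCN, rt to 40 °C, syringe‑pump addition (about 1 mM)
Reagents that add atoms: none
Why: Intramolecular Horner–Wadsworth–Emmons olefination under Masamune–Roush conditions at high dilution; the E‑enoate (ester trans to C6) is both the normal outcome and the less strained endocyclic‑cis geometry for an 11‑membered ring.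

**Step 27**
Reactants: 31 ethyl (1R,2S,3E,5S,7E,11R)-2-[(tert-butyldimethylsilyl)oxy]-1,5-dimethyl-5-(4-methylpent-3-en-1-yl)-12-oxabicyclo[9.1.0]dodeca-3,7-diene-8-carboxylate
Product: 32 [(1R,2S,3E,5S,7E,11R)-2-[(tert-butyldimethylsilyl)oxy]-1,5-dimethyl-5-(4-methylpent-3-en-1-yl)-12-oxabicyclo[9.1.0]dodeca-3,7-dien-8-yl]methanol
Conditions: iBu2AlH (2.5 equiv), CH2Cl2, −78 °C
Reagents that add atoms: none
Why: 1,2‑Reduction of the enoate to the allylic alcohol; the trisubstituted epoxide is inert at −78 °C with the neighbouring oxygen silylated.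

**Step 28**
Reactants: 32 [(1R,2S,3E,5S,7E,11R)-2-[(tert-butyldimethylsilyl)oxy]-1,5-dimethyl-5-(4-methylpent-3-en-1-yl)-12-oxabicyclo[9.1.0]dodeca-3,7-dien-8-yl]methanol
Product: 33 (1S,2S,3E,5S,7E,11R)-8-(hydroxymethyl)-1,5-dimethyl-5-(4-methylpent-3-en-1-yl)-12-oxabicyclo[9.1.0]dodeca-3,7-dien-2-ol
Conditions: nBu4NF, AcOH, THF, rt
Reagents that add atoms: none
Why: Buffered fluoride desilylation frees the C2 carbinol without Payne rearrangement (the C1 descriptor changes only by CIP priority).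

**Step 29**
Reactants: 33 (1S,2S,3E,5S,7E,11R)-8-(hydroxymethyl)-1,5-dimethyl-5-(4-methylpent-3-en-1-yl)-12-oxabicyclo[9.1.0]dodeca-3,7-dien-2-ol
Product: 34 (1S,2S,3E,5S,7E,11R)-8-{[(tert-butyldimethylsilyl)oxy]methyl}-1,5-dimethyl-5-(4-methylpent-3-en-1-yl)-12-oxabicyclo[9.1.0]dodeca-3,7-dien-2-ol
Conditions: TBSCl (1.1 equiv), imidazole, CH2Cl2, −20 °C to 0 °C
Reagents that add atoms: tert‑butyldimethylsilyl chloride, CC(C)(C)[Si](C)(C)Cl
Why: Selective silylation of the unhindered primary allylic alcohol over the hindered secondary carbinol.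

**Step 30**
Reactants: 34 (1S,2S,3E,5S,7E,11R)-8-{[(tert-butyldimethylsilyl)oxy]methyl}-1,5-dimethyl-5-(4-methylpent-3-en-1-yl)-12-oxabicyclo[9.1.0]dodeca-3,7-dien-2-ol
Product: 35 (1R,2S,3E,5S,7E,11R)-8-{[(tert-butyldimethylsilyl)oxy]methyl}-1,5-dimethyl-5-(4-methylpent-3-en-1-yl)-12-oxabicyclo[9.1.0]dodeca-3,7-dien-2-yl 3-methylbut-2-enoate
Conditions: 3‑methylbut‑2‑enoyl chloride, pyridine, DMAP (cat.), CH2Cl2, 0 °C to rt
Reagents that add atoms: 3‑methylbut‑2‑enoyl chloride, CC(C)=CC(=O)Cl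
Why: DMAP‑catalysed acylation with retention at C2; pyridine as the only base limits deconjugation of the senecioyl group through a vinylketene.

**Step 31**
Reactants: 35 (1R,2S,3E,5S,7E,11R)-8-{[(tert-butyldimethylsilyl)oxy]methyl}-1,5-dimethyl-5-(4-methylpent-3-en-1-yl)-12-oxabicyclo[9.1.0]dodeca-3,7-dien-2-yl 3-methylbut-2-enoate
Product: 36 (1R,2S,3E,5S,7E,11R)-8-(hydroxymethyl)-1,5-dimethyl-5-(4-methylpent-3-en-1-yl)-12-oxabicyclo[9.1.0]dodeca-3,7-dien-2-yl 3-methylbut-2-enoate (CNP0318149.1)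
Conditions: HF·pyridine, pyridine, THF, 0 °C
Reagents that add atoms: none
Why: Buffered HF cleaves the primary allylic silyl ether and leaves the ester and epoxide intact.

## Compound list

1 | geraniol, (2E)-3,7-dimethylocta-2,6-dien-1-ol | CC(C)=CCC/C(C)=C/CO | starting material
2 | [(2R,3R)-3-methyl-3-(4-methylpent-3-en-1-yl)oxiran-2-yl]methanol | CC(C)=CCC[C@@]1(C)O[C@@H]1CO | intermediate
3 | tert-butyldimethyl{[(2R,3R)-3-methyl-3-(4-methylpent-3-en-1-yl)oxiran-2-yl]methoxy}silane | CC(C)=CCC[C@@]1(C)O[C@@H]1CO[Si](C)(C)C(C)(C)C | intermediate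
4 | (2R)-2-{[(tert-butyldimethylsilyl)oxy]methyl}-2,6-dimethylhept-5-enal | CC(C)=CCC[C@](C)(CO[Si](C)(C)C(C)(C)C)C=O | intermediate
5 | tert-butyl{[(2S)-2-ethenyl-2,6-dimethylhept-5-en-1-yl]oxy}dimethylsilane | CC(C)=CCC[C@](C)(CO[Si](C)(C)C(C)(C)C)C=C | intermediate
6 | B-alkyl-9-BBN adduct, 9-[(3R)-3-{[(tert-butyldimethylsilyl)oxy]methyl}-3,7-dimethyloct-6-en-1-yl]-9-borabicyclo[3.3.1]nonane | CC(C)=CCC[C@](C)(CO[Si](C)(C)C(C)(C)C)CCB1C2CCCC1CCC2 | intermediate (not isolated)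
7 | (3S)-3-{[(tert-butyldimethylsilyl)oxy]methyl}-3,7-dimethyloct-6-en-1-ol | CC(C)=CCC[C@](C)(CO[Si](C)(C)C(C)(C)C)CCO | intermediate
8 | tert-butyl{[(2S)-2-{2-[(4-methoxyphenyl)methoxy]ethyl}-2,6-dimethylhept-5-en-1-yl]oxy}dimethylsilane | CC(C)=CCC[C@](C)(CO[Si](C)(C)C(C)(C)C)CCOCc1ccc(OC)cc1 | intermediate
9 | (2S)-2-{2-[(4-methoxyphenyl)methoxy]ethyl}-2,6-dimethylhept-5-en-1-ol | CC(C)=CCC[C@](C)(CO)CCOCc1ccc(OC)cc1 | intermediate
10 | (2S)-2-{2-[(4-methoxyphenyl)methoxy]ethyl}-2,6-dimethylhept-5-enal | CC(C)=CCC[C@](C)(C=O)CCOCc1ccc(OC)cc1 | intermediate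
11 | propane-1,3-diol | OCCCO | starting material
12 | 3-[(tert-butyldimethylsilyl)oxy]propan-1-ol | OCCCO[Si](C)(C)C(C)(C)C | intermediate
13 | 3-[(tert-butyldimethylsilyl)oxy]propanal | O=CCCO[Si](C)(C)C(C)(C)C | intermediate
14 | ethyl (2Z)-5-[(tert-butyldimethylsilyl)oxy]-2-methylpent-2-enoate | CCOC(=O)/C(C)=C\CCO[Si](C)(C)C(C)(C)C | intermediate
15 | (2Z)-5-[(tert-butyldimethylsilyl)oxy]-2-methylpent-2-en-1-ol | OC/C(C)=C\CCO[Si](C)(C)C(C)(C)C | intermediate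
16 | [(2S,3R)-3-{2-[(tert-butyldimethylsilyl)oxy]ethyl}-2-methyloxiran-2-yl]methanol | OC[C@]1(C)O[C@@H]1CCO[Si](C)(C)C(C)(C)C | intermediate
17 | (2R,3R)-3-{2-[(tert-butyldimethylsilyl)oxy]ethyl}-2-methyloxirane-2-carbaldehyde | O=C[C@]1(C)O[C@@H]1CCO[Si](C)(C)C(C)(C)C | intermediate
18 | 1-[(2S,3R)-3-{2-[(tert-butyldimethylsilyl)oxy]ethyl}-2-methyloxiran-2-yl]ethan-1-ol (both carbinol epimers) | CC(O)[C@]1(C)O[C@@H]1CCO[Si](C)(C)C(C)(C)C | intermediate
19 | 1-[(2R,3R)-3-{2-[(tert-butyldimethylsilyl)oxy]ethyl}-2-methyloxiran-2-yl]ethan-1-one | CC(=O)[C@]1(C)O[C@@H]1CCO[Si](C)(C)C(C)(C)C | intermediate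
20 | lithium enolate of 19, lithium 1-[(2R,3R)-3-{2-[(tert-butyldimethylsilyl)oxy]ethyl}-2-methyloxiran-2-yl]ethen-1-olate | C=C(O[Li])[C@]1(C)O[C@@H]1CCO[Si](C)(C)C(C)(C)C | intermediate (not isolated)
21 | (4S)-1-[(2R,3R)-3-{2-[(tert-butyldimethylsilyl)oxy]ethyl}-2-methyloxiran-2-yl]-3-hydroxy-4-{2-[(4-methoxyphenyl)methoxy]ethyl}-4,8-dimethylnon-7-en-1-one (both C3 epimers) | CC(C)=CCC[C@](C)(C(O)CC(=O)[C@]1(C)O[C@@H]1CCO[Si](C)(C)C(C)(C)C)CCOCc1ccc(OC)cc1 | intermediate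
22 | mesylate of 21, (4S)-1-[(2R,3R)-3-{2-[(tert-butyldimethylsilyl)oxy]ethyl}-2-methyloxiran-2-yl]-4-{2-[(4-methoxyphenyl)methoxy]ethyl}-4,8-dimethyl-1-oxonon-7-en-3-yl methanesulfonate | CC(C)=CCC[C@](C)(C(OS(C)(=O)=O)CC(=O)[C@]1(C)O[C@@H]1CCO[Si](C)(C)C(C)(C)C)CCOCc1ccc(OC)cc1 | intermediate (not isolated)
23 | (2E,4S)-1-[(2R,3R)-3-{2-[(tert-butyldimethylsilyl)oxy]ethyl}-2-methyloxiran-2-yl]-4-{2-[(4-methoxyphenyl)methoxy]ethyl}-4,8-dimethylnona-2,7-dien-1-one | CC(C)=CCC[C@](C)(/C=C/C(=O)[C@]1(C)O[C@@H]1CCO[Si](C)(C)C(C)(C)C)CCOCc1ccc(OC)cc1 | intermediate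
24 | (1S,2E,4S)-1-[(2S,3R)-3-{2-[(tert-butyldimethylsilyl)oxy]ethyl}-2-methyloxiran-2-yl]-4-{2-[(4-methoxyphenyl)methoxy]ethyl}-4,8-dimethylnona-2,7-dien-1-ol | CC(C)=CCC[C@](C)(/C=C/[C@H](O)[C@]1(C)O[C@@H]1CCO[Si](C)(C)C(C)(C)C)CCOCc1ccc(OC)cc1 | intermediate
25 | tert-butyl({(1S,2E,4S)-1-[(2R,3R)-3-{2-[(tert-butyldimethylsilyl)oxy]ethyl}-2-methyloxiran-2-yl]-4-{2-[(4-methoxyphenyl)methoxy]ethyl}-4,8-dimethylnona-2,7-dien-1-yl}oxy)dimethylsilane | CC(C)=CCC[C@](C)(/C=C/[C@H](O[Si](C)(C)C(C)(C)C)[C@]1(C)O[C@@H]1CCO[Si](C)(C)C(C)(C)C)CCOCc1ccc(OC)cc1 | intermediate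
26 | 2-[(2R,3R)-3-[(1S,2E,4S)-1-[(tert-butyldimethylsilyl)oxy]-4-{2-[(4-methoxyphenyl)methoxy]ethyl}-4,8-dimethylnona-2,7-dien-1-yl]-3-methyloxiran-2-yl]ethan-1-ol | CC(C)=CCC[C@](C)(/C=C/[C@H](O[Si](C)(C)C(C)(C)C)[C@]1(C)O[C@@H]1CCO)CCOCc1ccc(OC)cc1 | intermediate
27 | tert-butyl({(1S,2E,4S)-1-[(2R,3R)-3-(2-iodoethyl)-2-methyloxiran-2-yl]-4-{2-[(4-methoxyphenyl)methoxy]ethyl}-4,8-dimethylnona-2,7-dien-1-yl}oxy)dimethylsilane | CC(C)=CCC[C@](C)(/C=C/[C@H](O[Si](C)(C)C(C)(C)C)[C@]1(C)O[C@@H]1CCI)CCOCc1ccc(OC)cc1 | intermediate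
28 | ethyl 4-[(2R,3R)-3-[(1S,2E,4S)-1-[(tert-butyldimethylsilyl)oxy]-4-{2-[(4-methoxyphenyl)methoxy]ethyl}-4,8-dimethylnona-2,7-dien-1-yl]-3-methyloxiran-2-yl]-2-(diethoxyphosphoryl)butanoate (both C2 epimers) | CC(C)=CCC[C@](C)(/C=C/[C@H](O[Si](C)(C)C(C)(C)C)[C@]1(C)O[C@@H]1CCC(C(=O)OCC)P(=O)(OCC)OCC)CCOCc1ccc(OC)cc1 | intermediate
29 | ethyl 4-[(2R,3R)-3-[(1S,2E,4S)-1-[(tert-butyldimethylsilyl)oxy]-4-(2-hydroxyethyl)-4,8-dimethylnona-2,7-dien-1-yl]-3-methyloxiran-2-yl]-2-(diethoxyphosphoryl)butanoate | CC(C)=CCC[C@](C)(/C=C/[C@H](O[Si](C)(C)C(C)(C)C)[C@]1(C)O[C@@H]1CCC(C(=O)OCC)P(=O)(OCC)OCC)CCO | intermediate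
30 | ethyl 4-[(2R,3R)-3-[(1S,2E,4S)-1-[(tert-butyldimethylsilyl)oxy]-4,8-dimethyl-4-(2-oxoethyl)nona-2,7-dien-1-yl]-3-methyloxiran-2-yl]-2-(diethoxyphosphoryl)butanoate | CC(C)=CCC[C@](C)(/C=C/[C@H](O[Si](C)(C)C(C)(C)C)[C@]1(C)O[C@@H]1CCC(C(=O)OCC)P(=O)(OCC)OCC)CC=O | intermediate
31 | ethyl (1R,2S,3E,5S,7E,11R)-2-[(tert-butyldimethylsilyl)oxy]-1,5-dimethyl-5-(4-methylpent-3-en-1-yl)-12-oxabicyclo[9.1.0]dodeca-3,7-diene-8-carboxylate (ring numbered as in the target) | CC(C)=CCC[C@]1(C)/C=C/[C@H](O[Si](C)(C)C(C)(C)C)[C@]2(C)O[C@@H]2CC/C(C(=O)OCC)=C\C1 | intermediate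
32 | [(1R,2S,3E,5S,7E,11R)-2-[(tert-butyldimethylsilyl)oxy]-1,5-dimethyl-5-(4-methylpent-3-en-1-yl)-12-oxabicyclo[9.1.0]dodeca-3,7-dien-8-yl]methanol | CC(C)=CCC[C@]1(C)/C=C/[C@H](O[Si](C)(C)C(C)(C)C)[C@]2(C)O[C@@H]2CC/C(CO)=C\C1 | intermediate
33 | (1S,2S,3E,5S,7E,11R)-8-(hydroxymethyl)-1,5-dimethyl-5-(4-methylpent-3-en-1-yl)-12-oxabicyclo[9.1.0]dodeca-3,7-dien-2-ol | CC(C)=CCC[C@]1(C)/C=C/[C@H](O)[C@]2(C)O[C@@H]2CC/C(CO)=C\C1 | intermediate
34 | (1S,2S,3E,5S,7E,11R)-8-{[(tert-butyldimethylsilyl)oxy]methyl}-1,5-dimethyl-5-(4-methylpent-3-en-1-yl)-12-oxabicyclo[9.1.0]dodeca-3,7-dien-2-ol | CC(C)=CCC[C@]1(C)/C=C/[C@H](O)[C@]2(C)O[C@@H]2CC/C(CO[Si](C)(C)C(C)(C)C)=C\C1 | intermediate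
35 | (1R,2S,3E,5S,7E,11R)-8-{[(tert-butyldimethylsilyl)oxy]methyl}-1,5-dimethyl-5-(4-methylpent-3-en-1-yl)-12-oxabicyclo[9.1.0]dodeca-3,7-dien-2-yl 3-methylbut-2-enoate | CC(C)=CCC[C@]1(C)/C=C/[C@H](OC(=O)C=C(C)C)[C@]2(C)O[C@@H]2CC/C(CO[Si](C)(C)C(C)(C)C)=C\C1 | intermediate
36 | (1R,2S,3E,5S,7E,11R)-8-(hydroxymethyl)-1,5-dimethyl-5-(4-methylpent-3-en-1-yl)-12-oxabicyclo[9.1.0]dodeca-3,7-dien-2-yl 3-methylbut-2-enoate (CNP0318149.1) | CC(C)=CCC[C@]1(C)/C=C/[C@H](OC(=O)C=C(C)C)[C@]2(C)O[C@@H]2CC/C(CO)=C\C1 | target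

## Step count and risks

Total step count: 31. Longest linear sequence: 23 steps (steps 1–8, or the equally long 9–16, followed by 17–31).

**Step 3 (epoxy silyl ether rearrangement).** It needs a bulky, specially prepared aluminium reagent, and the product aldehyde could undergo Lewis‑acid side reactions with the prenyl alkene. The fallback sets out from geraniol 1 and comes back at 5. Geraniol 1 is acylated (ClCO2Me, pyridine) to geranyl methyl carbonate F1. Copper‑catalysed enantioselective SN2′ allylic borylation (CuCl, a chiral N‑heterocyclic carbene ligand in the enantiomer that gives the R product, NaOMe, B2pin2) gives the tertiary pinacol allylboronate F2, which already carries the quaternary stereocentre. Matteson one‑carbon homologation (BrCH2Cl, nBuLi, −78 °C to rt; stereoretentive 1,2‑shift) gives the homologated pinacol boronate F3. Oxidation with NaOH/H2O2 gives the neopentyl alcohol F4, and TBSCl/imidazole returns to 5. This replaces steps 1–4.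

**Step 19 (diastereoselective ketone reduction).** The chelate model is well founded for epoxy ketones, but this substrate carries both an α‑methyl group and a cis‑substituted oxirane, so the facial bias could be eroded or reversed. The fallback sets out from enone 23 and comes back at 24. If the reduction of 23 delivers mainly the wrong carbinol, the (1R)-epimeric alcohol F5, that alcohol is inverted by a Mitsunobu reaction (4‑nitrobenzoic acid, PPh3, diisopropyl azodicarboxylate) to the inverted 4‑nitrobenzoate F6. Mild methanolysis (K2CO3, MeOH, 0 °C) then returns to 24. Stereocontrol thus moves from the hydride addition to an SN2 inversion.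

**Step 26 (11‑membered ring closure).** Medium‑ring strain and competing dimerisation make the macrocyclic olefination the most uncertain step. The fallback sets out from iodide 27 and comes back at 31, closing the ring at the C8–C9 single bond instead of the C7=C8 alkene. DDQ removes the PMB group from 27 to give the iodo alcohol F7. Oxidation with (nPr4N)RuO4 and N‑methylmorpholine N‑oxide gives the iodo aldehyde F8. Wittig reaction with ethyl 2‑bromo‑2‑(triphenyl‑λ5‑phosphanylidene)acetate gives the (Z)-α-bromo enoate F9, in which bromine is cis to C6 and the alkene geometry is already fixed. Nickel‑catalysed intramolecular reductive sp3–sp2 coupling of the alkyl iodide with the vinyl bromide (NiBr2(MeOCH2CH2OMe), 4,4′‑di‑tert‑butyl‑2,2′‑bipyridine, Zn, NaI, N,N‑dimethylacetamide, syringe‑pump dilution) proceeds with retention of alkene geometry and returns to macrocyclic ester 31. This reductive macrocyclisation is precedented mainly intermolecularly, so it is itself speculative for an 11‑membered ring.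

## Further compounds

F1 | step 3 | (2E)-3,7-dimethylocta-2,6-dien-1-yl methyl carbonate | CC(C)=CCC/C(C)=C/COC(=O)OC
F2 | step 3 | 2-[(3R)-3,7-dimethylocta-1,6-dien-3-yl]-4,4,5,5-tetramethyl-1,3,2-dioxaborolane | CC(C)=CCC[C@](C)(B1OC(C)(C)C(C)(C)O1)C=C
F3 | step 3 | 2-{[(2S)-2-ethenyl-2,6-dimethylhept-5-en-1-yl]}-4,4,5,5-tetramethyl-1,3,2-dioxaborolane | CC(C)=CCC[C@](C)(CB1OC(C)(C)C(C)(C)O1)C=C
F4 | step 3 | (2S)-2-ethenyl-2,6-dimethylhept-5-en-1-ol | CC(C)=CCC[C@](C)(CO)C=C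
F5 | step 19 | (1R,2E,4S)-1-[(2S,3R)-3-{2-[(tert-butyldimethylsilyl)oxy]ethyl}-2-methyloxiran-2-yl]-4-{2-[(4-methoxyphenyl)methoxy]ethyl}-4,8-dimethylnona-2,7-dien-1-ol | CC(C)=CCC[C@](C)(/C=C/[C@@H](O)[C@]1(C)O[C@@H]1CCO[Si](C)(C)C(C)(C)C)CCOCc1ccc(OC)cc1
F6 | step 19 | (1S,2E,4S)-1-[(2R,3R)-3-{2-[(tert-butyldimethylsilyl)oxy]ethyl}-2-methyloxiran-2-yl]-4-{2-[(4-methoxyphenyl)methoxy]ethyl}-4,8-dimethylnona-2,7-dien-1-yl 4-nitrobenzoate | CC(C)=CCC[C@](C)(/C=C/[C@H](OC(=O)c1ccc(cc1)[N+](=O)[O-])[C@]2(C)O[C@@H]2CCO[Si](C)(C)C(C)(C)C)CCOCc1ccc(OC)cc1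
F7 | step 26 | (3S,4E,6S)-6-[(tert-butyldimethylsilyl)oxy]-6-[(2R,3R)-3-(2-iodoethyl)-2-methyloxiran-2-yl]-3-methyl-3-(4-methylpent-3-en-1-yl)hex-4-en-1-ol | CC(C)=CCC[C@](C)(/C=C/[C@H](O[Si](C)(C)C(C)(C)C)[C@]1(C)O[C@@H]1CCI)CCO
F8 | step 26 | (3S,4E,6S)-6-[(tert-butyldimethylsilyl)oxy]-6-[(2R,3R)-3-(2-iodoethyl)-2-methyloxiran-2-yl]-3-methyl-3-(4-methylpent-3-en-1-yl)hex-4-enal | CC(C)=CCC[C@](C)(/C=C/[C@H](O[Si](C)(C)C(C)(C)C)[C@]1(C)O[C@@H]1CCI)CC=O
F9 | step 26 | ethyl (2Z,5S,6E,8S)-2-bromo-8-[(tert-butyldimethylsilyl)oxy]-8-[(2R,3R)-3-(2-iodoethyl)-2-methyloxiran-2-yl]-5-methyl-5-(4-methylpent-3-en-1-yl)octa-2,6-dienoate | CC(C)=CCC[C@](C)(/C=C/[C@H](O[Si](C)(C)C(C)(C)C)[C@]1(C)O[C@@H]1CCI)C/C=C(\Br)C(=O)OCC
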